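**Plan**

- Numbering follows isochromene (C1, O2, C3, C4, C4a, C5–C8, C8a); ring A is the carbocycle and ring B the pyran. The target is (7R)-7-decanoyloxy-3-heptyl-7-methyl-6H-isochromene-6,8(7H)-dione.
- Enabling feature: ring B is a 4-ylidene-4H-pyran whose O2–C1=C8a–C4a segment is the 1-oxadiene of a 2-formyl enone carried by ring A. Ring A on its own is a dearomatised 2-methylphloroglucinol in which C7 lies between two equivalent carbonyls.
- Cuts, in retrosynthetic order: C6=O back to a silyl-protected carbinol; ring B at O2–C3 and C4–C4a (oxa-Diels–Alder, with C3=C4 and C4a=C5 arising by loss of MeOH and HCl); C1–C8a and C4a–Cl (aminomethylenation and deoxychlorination of a 1,3-dione); C6–H (enzymatic carbonyl reduction); C7–O (Wessely acyloxylation).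
- Forward: the arene becomes ring A in step 1 with the decanoate in place. Ring A is then desymmetrised, protected and converted into a β-chlorovinyl aldehyde; ring B with the heptyl chain is annulated in one operation; C6 is returned to the ketone last.
- Stereochemistry: C7 is the only stereocentre of the target. It becomes stereogenic when a ketoreductase reduces one of the two enantiotopic carbonyls of the achiral trione. It is quaternary and keeps an sp3 C6 neighbour until the final step, so no symmetric enolate can erase it.

Key step: step 7

Assumption: a ketoreductase from a screening panel is taken to reduce the enantiotopic carbonyl that leads to the (1R) hydroxy dione 4; the carbinol centre is written as (2R) (both oxygens cis), but either epimer would serve because this centre becomes a ketone in step 9.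

**Route**

Step 1
Reactants: 1 2-methylbenzene-1,3,5-triol (2-methylphloroglucinol); 2 decanoic acid
Product: 3 1-methyl-2,4,6-trioxocyclohexyl decanoate (achiral, present mainly as its enol)
Conditions: Pb(OAc)4 (1.1 equiv), 2 (4.5 equiv), toluene, 40 °C, AcOH removed under reduced pressure; then 1, EtOAc/CH2Cl2, 0 °C
Reagents that add atoms: none
Why: Wessely oxidation, in which the aryloxy derivative of tetravalent lead passes a decanoate ligand to the methyl-bearing ortho carbon, giving a dienone that cannot rearomatise and settles as the enolised trione; no stereocentre arises because the two carbonyls flanking the quaternary carbon are equivalent.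

Step 2
Reactants: 3 1-methyl-2,4,6-trioxocyclohexyl decanoate
Product: 4 (1R,2R)-2-hydroxy-1-methyl-4,6-dioxocyclohexyl decanoate
Conditions: ketoreductase (NADPH-dependent, chosen from a screening panel), NADP+ (cat.), i-PrOH (10 vol%), KH2PO4/K2HPO4 buffer pH 6.5, 30 °C; extraction at pH 4, crude product used at once
Reagents that add atoms: none
Why: Enzymatic desymmetrising carbonyl reduction as known for 2,2-disubstituted cyclic 1,3-diketones: at this pH the trione is a vinylogous carboxylate whose only ketone-like carbonyl is one of the two enantiotopic ones beside the quaternary carbon, so hydride transfer from NADPH inside the enzyme pocket to one carbonyl on one face should set C1 (the later C7) and the carbinol centre together.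

Step 3
Reactants: 4 (1R,2R)-2-hydroxy-1-methyl-4,6-dioxocyclohexyl decanoate
Product: 6 (1R,2R)-2-[(tert-butyldimethylsilyl)oxy]-1-methyl-4,6-dioxocyclohexyl decanoate, via bis-silyl enol ether 5 (not isolated)
Conditions: TBSOTf (2.4 equiv), 2,6-lutidine, CH2Cl2, −40 to 0 °C; then aq. citric acid, THF, 0 °C
Reagents that add atoms: tert-butyldimethylsilyl trifluoromethanesulfonate (TBSOTf), CC(C)(C)[Si](C)(C)OS(=O)(=O)C(F)(F)F
Why: Silyl ether protection with a silyl triflate, which should cap the hindered secondary alcohol at low temperature before the neighbouring decanoyl group can migrate; the enol is silylated as well, but this vinylogous silyl ester is cleaved again in the mildly acidic work-up.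

Step 4
Reactants: 6 (1R,2R)-2-[(tert-butyldimethylsilyl)oxy]-1-methyl-4,6-dioxocyclohexyl decanoate
Product: 7 (1R,2R)-2-[(tert-butyldimethylsilyl)oxy]-5-[(dimethylamino)methylidene]-1-methyl-4,6-dioxocyclohexyl decanoate
Conditions: Me2NCH(OMe)2 (1.2 equiv), toluene, 0 °C to rt
Reagents that add atoms: N,N-dimethylformamide dimethyl acetal, COC(OC)N(C)C
Why: Aminomethylenation of a cyclic 1,3-dione with an amide acetal, in which the CH2 between the two carbonyls is the only nucleophilic carbon, so the one-carbon unit (the future C1) enters there under neutral conditions that spare the silyl ether and the ester.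

Step 5
Reactants: 7 (1R,2R)-2-[(tert-butyldimethylsilyl)oxy]-5-[(dimethylamino)methylidene]-1-methyl-4,6-dioxocyclohexyl decanoate
Product: 9 (1R,2R)-2-[(tert-butyldimethylsilyl)oxy]-4-chloro-5-formyl-1-methyl-6-oxocyclohex-4-en-1-yl decanoate, via chlorovinyl iminium chloride 8 (not isolated)
Conditions: (COCl)2 (1.05 equiv), CH2Cl2, −40 to 0 °C; then cold aq. NaOAc
Reagents that add atoms: oxalyl chloride, O=C(Cl)C(=O)Cl; water, O
Why: Deoxychlorination of a vinylogous amide, the second half of a Vilsmeier–Haack–Arnold chloroformylation: oxalyl chloride should acylate the more accessible and more electron-rich carbonyl oxygen (the one remote from the quaternary carbon), chloride then displaces it at that carbon with loss of CO and CO2, and water hydrolyses the iminium ion to the aldehyde.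

Step 6
Reactants: 10 methyl octanoate
Product: 11 2-methoxynon-1-ene
Conditions: Cp2TiMe2 (2 equiv), toluene, 70 °C, dark; filtration through basic alumina, distillation
Reagents that add atoms: dimethyltitanocene Cp2TiMe2, [CH3-].[CH3-].[Ti+4].c1cc[cH-]c1.c1cc[cH-]c1
Why: Petasis methylenation of an ester, in which the titanium methylidene formed on heating adds to the ester carbonyl and the oxatitanacyclobutane collapses to the enol ether, so the double bond can only be terminal.

Step 7
Reactants: 9 (1R,2R)-2-[(tert-butyldimethylsilyl)oxy]-4-chloro-5-formyl-1-methyl-6-oxocyclohex-4-en-1-yl decanoate; 11 2-methoxynon-1-ene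
Product: 14 (6R,7R)-6-[(tert-butyldimethylsilyl)oxy]-3-heptyl-7-methyl-8-oxo-7,8-dihydro-6H-isochromen-7-yl decanoate, via chloro ketal cycloadduct 12 (not isolated), via methoxy dienyl ketal 13 (not isolated)
Conditions: 11 (3 equiv), 2,6-lutidine (2.5 equiv), toluene, 25 to 60 °C
Reagents that add atoms: none
Why: Once the formyl group turns s-cis to C8a=C4a it forms an electron-poor 1-oxadiene (formyl O, C1, C8a, C4a; lowered further by the C8 ketone and the chlorine) that should take up the electron-rich enol ether in an inverse-electron-demand oxa-Diels–Alder reaction, the CH2 terminus bonding to C4a slightly ahead of O–C3 bond formation, after which 2,6-lutidine removes HCl from the allylic tertiary chloride 12 (proton from C5) and the lutidinium chloride so formed catalyses loss of methanol from ketal 13 across C3–C4. The closest known reactions are the hetero-Diels–Alder additions of enol ethers to 2-formyl enones, 3-formylchromones and alkylidene 1,3-dicarbonyl compounds, and a stepwise addition–elimination at C4a followed by ring closure would lead to the same product. Ring B closes as a six-membered ring by [4+2] cycloaddition, O2–C3 and C4–C4a being formed in one suprafacial event. No new stereocentre survives, since C3 and C4a become sp2 in the two eliminations, and C7 is untouched because it bears no hydrogen and has no enolisable neighbour under these conditions. The step needs chemoselectivity for the formyl over the ketone oxadiene, which the ring secures by locking C8=O s-trans to C8a=C4a, and regioselectivity (C4 to C4a, oxygen to C3), which the matched polarity of the enal β-carbon and the nucleophilic CH2 of the enol ether secures. The excess of enol ether and the pyridine buffer are meant to keep the acid-labile silyl ether and enol ether intact while HCl is released.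

Step 8
Reactants: 14 (6R,7R)-6-[(tert-butyldimethylsilyl)oxy]-3-heptyl-7-methyl-8-oxo-7,8-dihydro-6H-isochromen-7-yl decanoate
Product: 15 (6R,7R)-3-heptyl-6-hydroxy-7-methyl-8-oxo-7,8-dihydro-6H-isochromen-7-yl decanoate
Conditions: HF·pyridine, pyridine, THF, 0 °C to rt; crude alcohol used directly
Reagents that add atoms: none
Why: Fluoride-mediated desilylation, run in a pyridine-buffered, weakly acidic medium to avoid both base-induced migration of the decanoyl group to the freed C6 hydroxyl and ionisation of the allylic C6–O bond.

Step 9
Reactants: 15 (6R,7R)-3-heptyl-6-hydroxy-7-methyl-8-oxo-7,8-dihydro-6H-isochromen-7-yl decanoate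
Product: 16 (7R)-3-heptyl-7-methyl-6,8-dioxo-7,8-dihydro-6H-isochromen-7-yl decanoate
Conditions: activated MnO2 (excess), CH2Cl2, rt
Reagents that add atoms: none
Why: MnO2 oxidation of an allylic alcohol: the C6 carbinol is allylic to C5=C4a and should be oxidised selectively under neutral conditions, which removes the auxiliary stereocentre and leaves the non-enolisable C7 centre as set in step 2.

**Compound list**

1 | 2-methylbenzene-1,3,5-triol (2-methylphloroglucinol) | Cc1c(O)cc(O)cc1O | starting material
2 | decanoic acid | CCCCCCCCCC(=O)O | starting material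
3 | 1-methyl-2,4,6-trioxocyclohexyl decanoate | CCCCCCCCCC(=O)OC1(C)C(=O)CC(=O)CC1=O | intermediate
4 | (1R,2R)-2-hydroxy-1-methyl-4,6-dioxocyclohexyl decanoate | CCCCCCCCCC(=O)O[C@]1(C)[C@H](O)CC(=O)CC1=O | intermediate
5 | (1R,2R)-2,4-bis[(tert-butyldimethylsilyl)oxy]-1-methyl-6-oxocyclohex-4-en-1-yl decanoate | CCCCCCCCCC(=O)O[C@]1(C)[C@H](O[Si](C)(C)C(C)(C)C)CC(O[Si](C)(C)C(C)(C)C)=CC1=O | intermediate
6 | (1R,2R)-2-[(tert-butyldimethylsilyl)oxy]-1-methyl-4,6-dioxocyclohexyl decanoate | CCCCCCCCCC(=O)O[C@]1(C)[C@H](O[Si](C)(C)C(C)(C)C)CC(=O)CC1=O | intermediate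
7 | (1R,2R)-2-[(tert-butyldimethylsilyl)oxy]-5-[(dimethylamino)methylidene]-1-methyl-4,6-dioxocyclohexyl decanoate | CCCCCCCCCC(=O)O[C@]1(C)[C@H](O[Si](C)(C)C(C)(C)C)CC(=O)C(=CN(C)C)C1=O | intermediate
8 | N-({(4R,5R)-4-[(tert-butyldimethylsilyl)oxy]-2-chloro-5-(decanoyloxy)-5-methyl-6-oxocyclohex-1-en-1-yl}methylidene)-N-methylmethanaminium chloride | CCCCCCCCCC(=O)O[C@]1(C)[C@H](O[Si](C)(C)C(C)(C)C)CC(Cl)=C(C=[N+](C)C)C1=O.[Cl-] | intermediate
9 | (1R,2R)-2-[(tert-butyldimethylsilyl)oxy]-4-chloro-5-formyl-1-methyl-6-oxocyclohex-4-en-1-yl decanoate | CCCCCCCCCC(=O)O[C@]1(C)[C@H](O[Si](C)(C)C(C)(C)C)CC(Cl)=C(C=O)C1=O | intermediate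
10 | methyl octanoate | CCCCCCCC(=O)OC | starting material
11 | 2-methoxynon-1-ene | C=C(OC)CCCCCCC | intermediate
12 | (6R,7R)-6-[(tert-butyldimethylsilyl)oxy]-4a-chloro-3-heptyl-3-methoxy-7-methyl-8-oxo-4,4a,5,6,7,8-hexahydro-3H-isochromen-7-yl decanoate (C3 and C4a unassigned) | CCCCCCCCCC(=O)O[C@]1(C)[C@H](O[Si](C)(C)C(C)(C)C)CC2(Cl)CC(CCCCCCC)(OC)OC=C2C1=O | intermediate
13 | (6R,7R)-6-[(tert-butyldimethylsilyl)oxy]-3-heptyl-3-methoxy-7-methyl-8-oxo-4,6,7,8-tetrahydro-3H-isochromen-7-yl decanoate (C3 unassigned) | CCCCCCCCCC(=O)O[C@]1(C)[C@H](O[Si](C)(C)C(C)(C)C)C=C2CC(CCCCCCC)(OC)OC=C2C1=O | intermediate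
14 | (6R,7R)-6-[(tert-butyldimethylsilyl)oxy]-3-heptyl-7-methyl-8-oxo-7,8-dihydro-6H-isochromen-7-yl decanoate | CCCCCCCCCC(=O)O[C@]1(C)[C@H](O[Si](C)(C)C(C)(C)C)C=C2C=C(CCCCCCC)OC=C2C1=O | intermediate
15 | (6R,7R)-3-heptyl-6-hydroxy-7-methyl-8-oxo-7,8-dihydro-6H-isochromen-7-yl decanoate | CCCCCCCCCC(=O)O[C@]1(C)[C@H](O)C=C2C=C(CCCCCCC)OC=C2C1=O | intermediate
16 | (7R)-3-heptyl-7-methyl-6,8-dioxo-7,8-dihydro-6H-isochromen-7-yl decanoate | CCCCCCCCCC(=O)O[C@]1(C)C(=O)C=C2C=C(CCCCCCC)OC=C2C1=O | target

**Step count**

Total: 9 steps. Longest linear sequence: 8 steps (steps 1–5 and 7–9, from 1); the enol ether arm is one step (step 6).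

**Steps most likely to fail**

Step 7. The cycloaddition at the fully substituted, chlorine-bearing C4a terminus may be slow. Acid-promoted hydrolysis or oligomerisation of the enol ether, or base-promoted loss of silanol from the β-silyloxy position of 9, could then take over, or methanol loss could stall at ketal 13. The fallback forms the same two ring B bonds one after the other. From 9, Sonogashira coupling with non-1-yne (PdCl2(PPh3)2, CuI, Et3N, THF, rt) should replace the activated vinylic chloride and give (1R,2R)-2-[(tert-butyldimethylsilyl)oxy]-5-formyl-1-methyl-4-(non-1-yn-1-yl)-6-oxocyclohex-4-en-1-yl decanoate F1. Cycloisomerisation of this ortho-alkynyl enal with AuCl(PPh3)/AgOTf (cat.) and 2,6-lutidine in CH2Cl2 would then proceed by 6-endo-dig attack of the formyl oxygen on the activated alkyne, giving a pyrylium intermediate, followed by shift of a C5 proton to C4. This is expected to give 14, where the route is rejoined.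

Step 1. Ligand transfer may go to the two unsubstituted ring carbons instead of the methyl-bearing one; those adducts rearomatise and are oxidised further to quinones, so the very electron-rich triol is consumed unproductively. The fallback blocks these positions. From 1, bromination (NBS, 2 equiv, MeCN, 0 °C) should give 2,4-dibromo-6-methylbenzene-1,3,5-triol F2. Wessely oxidation of F2 under the conditions of step 1 can then only dearomatise at the methyl-bearing carbon and should give 3,5-dibromo-1-methyl-2,4,6-trioxocyclohexyl decanoate F3. Its two activated C–Br bonds, each on a carbon between two carbonyls, would be reduced with aq. Na2SO3 in THF at 0 °C, returning to the route at 3.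

Step 2. The enzyme may not distinguish the two enantiotopic carbonyls well enough, or may not turn over the anionic, largely enolised substrate; long reaction times would also give the decanoyl group time to migrate to the new hydroxyl. The fallback replaces enzymatic recognition by a small-molecule bifunctional hydride-transfer catalyst acting on the neutral trione in an organic medium. From 3, asymmetric transfer hydrogenation with RuCl(p-cymene)[(S,S)-TsDPEN] or its (R,R) antipode, whichever leads to the (1R) series, in HCO2H/Et3N and CH2Cl2 at rt is a known desymmetrisation of 2,2-disubstituted cyclic 1,3-diketones. It should give 4 directly, with no new compound on the way (F0).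

Further compounds
F1 | step 7 | (1R,2R)-2-[(tert-butyldimethylsilyl)oxy]-5-formyl-1-methyl-4-(non-1-yn-1-yl)-6-oxocyclohex-4-en-1-yl decanoate | CCCCCCCCCC(=O)O[C@]1(C)[C@H](O[Si](C)(C)C(C)(C)C)CC(C#CCCCCCCC)=C(C=O)C1=O
F2 | step 1 | 2,4-dibromo-6-methylbenzene-1,3,5-triol | Cc1c(O)c(Br)c(O)c(Br)c1O
F3 | step 1 | 3,5-dibromo-1-methyl-2,4,6-trioxocyclohexyl decanoate | CCCCCCCCCC(=O)OC1(C)C(=O)C(Br)C(=O)C(Br)C1=O
F0 | step 2 | none | none
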